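**Remark on the chemistry:** the target, 7‑hydroxy‑6‑methoxy‑3‑(3,4,5‑trimethoxyphenyl)‑4H‑chromen‑4‑one, has no stereocentre and no stereogenic double bond, so it is achiral and no enantiocontrol is needed. Intermediates 8, 10, 11, 12 and 13 are racemic; their stereocentres become sp2 or vanish before the target.

**Plan**
- Retrosynthetic cuts: O1–C2 (ring C opened to a 2′‑hydroxy β‑keto acetal), then the C3–C1′ aryl bond by a retro‑1,2‑aryl shift back to C2 (= chalcone Cβ), then Cα=Cβ (Claisen–Schmidt), the C4a–C4 acyl bond (Nencki) and C8a–O (Dakin on isovanillin).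
- Enabling feature: C3 of the pyranone carries the B ring between C4=O and C2–H at formyl oxidation level, which is the pattern left when the B ring of a 1,3‑diarylpropenone shifts from C2 to C3. The C4′‑OMe para to the migrating carbon stabilises the bridged phenonium ion, and O1 sits ortho to the acyl group, ready to close on C2.
- Forward order: ring A is prepared from isovanillin (steps 1–3), the C6–C3–C6 chain is joined (step 4), the oxidative aryl migration modelled on isoflavone synthase gives the isoflavonoid skeleton (step 5), and ring C is closed last (step 6).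
- Stereochemistry: none in the target; the E‑enone of step 4 is the thermodynamic isomer, and the racemic centre made in step 5 is erased on aromatisation in step 6.

Key step: step 5

**Step 1**
Reactants: 1 isovanillin (3‑hydroxy‑4‑methoxybenzaldehyde)
Product: 3 4‑methoxybenzene‑1,3‑diol, via aryl formate 2 (not isolated)
Conditions: 30% aq H2O2 (1.2 equiv), cat. H2SO4, MeOH, 0 °C → rt, N2; aq Na2SO3 quench
Reagents that add atoms: hydrogen peroxide, OO
Why: acid‑catalysed Dakin (Baeyer–Villiger‑type) oxidation, in which the aryl group activated by the para‑methoxy group migrates in the Criegee adduct and formate 2 is methanolysed in situ.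

**Step 2**
Reactants: 3 4‑methoxybenzene‑1,3‑diol
Product: 4 1‑(2,4‑dihydroxy‑5‑methoxyphenyl)ethanone
Conditions: AcOH, anhydrous ZnCl2 (1.5 equiv), 120–130 °C, N2; then dil. HCl
Reagents that add atoms: acetic acid, CC(=O)O
Why: Nencki reaction (Friedel–Crafts C‑acylation of a resorcinol), which should go at C6 because it is ortho to one hydroxyl, para to the other and unhindered, whereas C2 lies between two oxygens.

**Step 3**
Reactants: 4 1‑(2,4‑dihydroxy‑5‑methoxyphenyl)ethanone
Product: 6 1‑[2,4‑bis(benzyloxy)‑5‑methoxyphenyl]ethanone, via monobenzyl ether 5 (not isolated)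
Conditions: BnBr (2.5 equiv), K2CO3 (3 equiv), cat. n‑Bu4NI, DMF, 70 °C
Reagents that add atoms: benzyl bromide, BrCc1ccccc1
Why: Williamson ether synthesis, in which the free 4‑OH reacts first and the hydrogen‑bonded 2‑OH follows with excess halide and heat, so that both oxidisable phenols are masked before the iodine(III) step.

**Step 4**
Reactants: 6 1‑[2,4‑bis(benzyloxy)‑5‑methoxyphenyl]ethanone; 7 3,4,5‑trimethoxybenzaldehyde
Product: 9 (E)‑1‑[2,4‑bis(benzyloxy)‑5‑methoxyphenyl]‑3‑(3,4,5‑trimethoxyphenyl)prop‑2‑en‑1‑one, via aldol adduct 8 (not isolated)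
Conditions: KOH (50% aq, 3 equiv), EtOH/THF, rt
Reagents that add atoms: none
Why: Claisen–Schmidt condensation of a methyl ketone with a non‑enolisable aldehyde, where E1cB dehydration of aldol 8 should give the thermodynamically favoured E‑enone.

**Step 5**
Reactants: 9 (E)‑1‑[2,4‑bis(benzyloxy)‑5‑methoxyphenyl]‑3‑(3,4,5‑trimethoxyphenyl)prop‑2‑en‑1‑one
Product: 11 1‑[2,4‑bis(benzyloxy)‑5‑methoxyphenyl]‑3,3‑dimethoxy‑2‑(3,4,5‑trimethoxyphenyl)propan‑1‑one, via α‑iodanyl β‑methoxy ketone 10 (not isolated)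
Conditions: PhI(OH)OTs (1.2 equiv), MeOH/CH2Cl2 3:1, rt → 40 °C; aq NaHCO3
Reagents that add atoms: methanol, CO
Why: The λ3‑iodane should add electrophilically to Cα of the enone while methanol captures the benzylic Cβ cation to give adduct 10; the C–I(III) bond then ionises (PhI as hypernucleofuge) with 1,2‑shift of the 3,4,5‑trimethoxyphenyl ring from Cβ to Cα through a bridged phenonium ion, and the methoxy‑stabilised oxocarbenium left at Cβ is trapped by a second methanol as the dimethyl acetal. The closest known reaction type is the hypervalent‑iodine (or thallium(III)) oxidative rearrangement of chalcones to 1,2‑diaryl‑3,3‑dimethoxypropan‑1‑ones, the laboratory counterpart of the enzymatic 2→3 aryl shift of isoflavone biosynthesis. No ring is closed in this step; ring C is closed in step 6. The one new stereocentre (C2 of the propanone) forms racemic and needs no control because it becomes sp2 C3 of the target. The step needs B‑ring migration rather than aroyl‑ring migration, and attack of iodine(III) on the alkene rather than on an arene or phenol: the first should be secured by the C4′‑methoxy group and by running in methanol without orthoformate, so that the hindered, electron‑rich ketone is not ketalised and aroyl migration would have to leave an acylium ion; the second by the two benzyl ethers.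

**Step 6**
Reactants: 11 1‑[2,4‑bis(benzyloxy)‑5‑methoxyphenyl]‑3,3‑dimethoxy‑2‑(3,4,5‑trimethoxyphenyl)propan‑1‑one
Product: 14 7‑hydroxy‑6‑methoxy‑3‑(3,4,5‑trimethoxyphenyl)‑4H‑chromen‑4‑one, via dihydroxy acetal 12 (not isolated), via 2‑methoxyisoflavanone 13 (not isolated)
Conditions: H2 (1 atm), 10% Pd/C, EtOAc/MeOH, rt; filter; then cat. conc. HCl, MeOH, 60 °C
Reagents that add atoms: none
Why: hydrogenolysis should remove both benzyl ethers, after which acid ionises the acetal to an oxocarbenium that the 2′‑OH captures (6‑exo‑trig, O1–C2 bond) and loss of methanol from 13 is driven by formation of the aromatic 4‑pyranone.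

**Compound list**
1 | isovanillin (3‑hydroxy‑4‑methoxybenzaldehyde) | COc1ccc(C=O)cc1O | starting material
2 | 3‑hydroxy‑4‑methoxyphenyl formate | COc1ccc(OC=O)cc1O | intermediate
3 | 4‑methoxybenzene‑1,3‑diol (4‑methoxyresorcinol) | COc1ccc(O)cc1O | intermediate
4 | 1‑(2,4‑dihydroxy‑5‑methoxyphenyl)ethanone | COc1cc(C(C)=O)c(O)cc1O | intermediate
5 | 1‑[4‑(benzyloxy)‑2‑hydroxy‑5‑methoxyphenyl]ethanone | COc1cc(C(C)=O)c(O)cc1OCc1ccccc1 | intermediate
6 | 1‑[2,4‑bis(benzyloxy)‑5‑methoxyphenyl]ethanone | COc1cc(C(C)=O)c(OCc2ccccc2)cc1OCc1ccccc1 | intermediate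
7 | 3,4,5‑trimethoxybenzaldehyde | COc1cc(C=O)cc(OC)c1OC | starting material
8 | 1‑[2,4‑bis(benzyloxy)‑5‑methoxyphenyl]‑3‑hydroxy‑3‑(3,4,5‑trimethoxyphenyl)propan‑1‑one (racemic) | COc1cc(C(=O)CC(O)c2cc(OC)c(OC)c(OC)c2)c(OCc2ccccc2)cc1OCc1ccccc1 | intermediate
9 | (E)‑1‑[2,4‑bis(benzyloxy)‑5‑methoxyphenyl]‑3‑(3,4,5‑trimethoxyphenyl)prop‑2‑en‑1‑one | COc1cc(C(=O)/C=C/c2cc(OC)c(OC)c(OC)c2)c(OCc2ccccc2)cc1OCc1ccccc1 | intermediate
10 | 1‑[2,4‑bis(benzyloxy)‑5‑methoxyphenyl]‑3‑methoxy‑2‑[phenyl(tosyloxy)‑λ3‑iodanyl]‑3‑(3,4,5‑trimethoxyphenyl)propan‑1‑one (racemic, diastereomer mixture) | COc1cc(C(=O)C(C(OC)c2cc(OC)c(OC)c(OC)c2)I(OS(=O)(=O)c2ccc(C)cc2)c2ccccc2)c(OCc2ccccc2)cc1OCc1ccccc1 | intermediate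
11 | 1‑[2,4‑bis(benzyloxy)‑5‑methoxyphenyl]‑3,3‑dimethoxy‑2‑(3,4,5‑trimethoxyphenyl)propan‑1‑one (racemic) | COC(OC)C(c1cc(OC)c(OC)c(OC)c1)C(=O)c1cc(OC)c(OCc2ccccc2)cc1OCc1ccccc1 | intermediate
12 | 1‑(2,4‑dihydroxy‑5‑methoxyphenyl)‑3,3‑dimethoxy‑2‑(3,4,5‑trimethoxyphenyl)propan‑1‑one (racemic) | COC(OC)C(c1cc(OC)c(OC)c(OC)c1)C(=O)c1cc(OC)c(O)cc1O | intermediate
13 | 7‑hydroxy‑2,6‑dimethoxy‑3‑(3,4,5‑trimethoxyphenyl)chroman‑4‑one (racemic, diastereomer mixture) | COC1Oc2cc(O)c(OC)cc2C(=O)C1c1cc(OC)c(OC)c(OC)c1 | intermediate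
14 | 7‑hydroxy‑6‑methoxy‑3‑(3,4,5‑trimethoxyphenyl)‑4H‑chromen‑4‑one | COc1cc2c(=O)c(-c3cc(OC)c(OC)c(OC)c3)coc2cc1O | target

**Total step count:** 6. **Longest linear sequence:** 6 steps (1 → 14; aldehyde 7 enters at step 4).

**Steps most likely to fail**

1. Step 5 (key step). The aryl shift may be slow, because the two meta‑methoxy groups reduce the donor strength of the migrating ring, which would let solvolysis of adduct 10 compete. The very electron‑rich aroyl ring could also migrate instead, giving an ester‑type rearrangement product. Fallback, from chalcone 9: Weitz–Scheffer epoxidation (30% H2O2, aq NaOH, MeOH/THF, 0 °C) should give the racemic trans‑epoxide [2,4‑bis(benzyloxy)‑5‑methoxyphenyl][3‑(3,4,5‑trimethoxyphenyl)oxiran‑2‑yl]methanone F1. BF3·OEt2 (cat., CH2Cl2, −20 → 0 °C) should open the benzylic C–O bond and trigger a 1,2‑acyl shift (Meinwald‑type rearrangement of a chalcone oxide) to the α‑formyl deoxybenzoin 3‑[2,4‑bis(benzyloxy)‑5‑methoxyphenyl]‑3‑oxo‑2‑(3,4,5‑trimethoxyphenyl)propanal F2, which has the same skeleton and oxidation level as 11. Hydrogenolysis (H2, Pd/C, EtOAc) should give 3‑(2,4‑dihydroxy‑5‑methoxyphenyl)‑3‑oxo‑2‑(3,4,5‑trimethoxyphenyl)propanal F3, expected to sit largely as its cyclic 2‑hydroxyisoflavanone hemiacetal. Brief warming with HCl/MeOH should dehydrate it, and the route is rejoined at 14.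

2. Step 1. The free, electron‑rich phenol and the even more oxidisable product 3 may be over‑oxidised to quinones by the peroxide, and aryl migration may be slow next to formation of the benzoic acid. Fallback, from 1: acetylation (Ac2O, pyridine) should give 5‑formyl‑2‑methoxyphenyl acetate F4. Baeyer–Villiger oxidation with mCPBA in CH2Cl2 should give 5‑(formyloxy)‑2‑methoxyphenyl acetate F5, in which the ring is deactivated against over‑oxidation. Methanolysis of both esters (K2CO3, MeOH, N2) rejoins the route at 3.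

3. Step 2. At 120–130 °C with ZnCl2 the air‑sensitive diol may suffer ether cleavage, O‑ or di‑acylation and tarring instead of clean mono‑C‑acylation. Fallback, from 3: Hoesch reaction with acetonitrile (ZnCl2, HCl gas, Et2O, 0 °C) should give the ketiminium salt 1‑(2,4‑dihydroxy‑5‑methoxyphenyl)ethan‑1‑iminium chloride F6 at low temperature with the same regiochemistry. Hydrolysis in hot water rejoins the route at 4.

**Further compounds**
F1 | step 5 | [2,4‑bis(benzyloxy)‑5‑methoxyphenyl][trans‑3‑(3,4,5‑trimethoxyphenyl)oxiran‑2‑yl]methanone (racemic, one enantiomer drawn) | COc1cc(C(=O)[C@@H]3O[C@H]3c2cc(OC)c(OC)c(OC)c2)c(OCc2ccccc2)cc1OCc1ccccc1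
F2 | step 5 | 3‑[2,4‑bis(benzyloxy)‑5‑methoxyphenyl]‑3‑oxo‑2‑(3,4,5‑trimethoxyphenyl)propanal (racemic) | O=CC(c1cc(OC)c(OC)c(OC)c1)C(=O)c1cc(OC)c(OCc2ccccc2)cc1OCc1ccccc1
F3 | step 5 | 3‑(2,4‑dihydroxy‑5‑methoxyphenyl)‑3‑oxo‑2‑(3,4,5‑trimethoxyphenyl)propanal (racemic) | O=CC(c1cc(OC)c(OC)c(OC)c1)C(=O)c1cc(OC)c(O)cc1O
F4 | step 1 | 5‑formyl‑2‑methoxyphenyl acetate | COc1ccc(C=O)cc1OC(C)=O
F5 | step 1 | 5‑(formyloxy)‑2‑methoxyphenyl acetate | COc1ccc(OC=O)cc1OC(C)=O
F6 | step 2 | 1‑(2,4‑dihydroxy‑5‑methoxyphenyl)ethan‑1‑iminium chloride | COc1cc(C(C)=[NH2+])c(O)cc1O.[Cl-]
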